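**Assumptions (one line each):**
- The NHK macrocyclization sets the C2 carbinol under ring-conformational control. I assume the required (2R) epimer is the major diastereomer and the minor one is removed chromatographically.
- The cross-metathesis gives mainly the E-trisubstituted alkene. I assume the Z isomer is removable by AgNO3-silica chromatography.

**Target configuration:** (2R,7R,8R); both trisubstituted alkenes E; the 7,8-epoxide is trans; the dihydrofuran ring carries a C1=C15 double bond with C2 and C17 cis.

## Retrosynthetic overview
1. The target is the acetate of a dihydrofuran alcohol, formed by Mitsunobu cyclodehydration of a Z-ene-1,4-diol (O–C17 bond).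
2. The Z-ene-diol comes from a 14-membered intramolecular Nozaki–Hiyama–Kishi (NHK) coupling (C2–C3 bond, sets C2) of an E-vinyl iodide with a butenolide-derived lactol, which is a masked Z-γ-hydroxy-enal.
3. The lactol's butenolide and the vinyl iodide arm are joined by E-selective cross-metathesis (C11=C12). One partner is a butenolide with an isopropenyl-type side chain, built by HWE on 2,2-dimethyl-1,3-dioxan-5-one.
4. The other partner is an epoxy vinyl iodide with a terminal alkene, built from 4-pentyn-1-ol by carboalumination, HWE, DIBAL, Sharpless epoxidation and allyl-cuprate coupling.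

## Route

**Step 1**
Reactants: 1 (4-pentyn-1-ol)
Product: 2 ((E)-5-iodo-4-methylpent-4-en-1-ol)
Conditions: Me3Al, Cp2ZrCl2, CH2Cl2, rt; then I2, THF, –30 °C
Reagents that add atoms: trimethylaluminium (C[Al](C)C, adds CH3); iodine (II, adds I)
Why: Negishi Zr-catalysed syn-methylalumination puts Me on the internal carbon and Al on the terminal carbon. I2 then replaces Al with retention, giving the E-trisubstituted vinyl iodide (I trans to the chain), which becomes the C3=C4 E-alkene.

**Step 2**
Reactants: 2
Product: 3 ((E)-5-iodo-4-methylpent-4-enal)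
Conditions: Dess–Martin periodinane, NaHCO3, CH2Cl2, 0 °C → rt
Reagents that add atoms: none
Why: Mild oxidation of the primary alcohol; the vinyl iodide is untouched and there is no stereocentre to epimerize.

**Step 3**
Reactants: 3; 4 (triethyl 2-phosphonopropionate)
Product: 5 (ethyl (2E,6E)-7-iodo-2,6-dimethylhepta-2,6-dienoate)
Conditions: NaH, THF, 0 °C → rt
Reagents that add atoms: none (the carbons come from reactant 4)
Why: Horner–Wadsworth–Emmons olefination of an aliphatic aldehyde with a 2-phosphonopropionate gives the E-trisubstituted enoate. This becomes C7=C8 and carries C8-Me and C9.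

**Step 4**
Reactants: 5
Product: 6 ((2E,6E)-7-iodo-2,6-dimethylhepta-2,6-dien-1-ol)
Conditions: DIBAL-H (2.5 equiv), CH2Cl2, –78 °C
Reagents that add atoms: none (hydride only)
Why: DIBAL reduces the conjugated ester to the allylic alcohol required for asymmetric epoxidation; the alkene geometry and the vinyl iodide are retained.

**Step 5**
Reactants: 6
Product: 7 ([(2R,3R)-3-[(3E)-4-iodo-3-methylbut-3-en-1-yl]-2-methyloxiran-2-yl]methanol)
Conditions: Ti(OiPr)4, D-(–)-DET, TBHP, 4 Å MS, CH2Cl2, –20 °C
Reagents that add atoms: tert-butyl hydroperoxide (CC(C)(C)OO, supplies the epoxide O)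
Why: Sharpless asymmetric epoxidation is directed by the allylic alcohol. D-(–)-tartrate delivers oxygen to the face giving (2R,3R), which is C8 = R and C7 = R in the target numbering. The trans-epoxide follows from the E-alkene, and the vinyl iodide is untouched.

**Step 6**
Reactants: 7
Product: 8 (the (2R,3R) epoxy tosylate)
Conditions: TsCl, Et3N, DMAP (cat.), CH2Cl2, 0 °C
Reagents that add atoms: p-toluenesulfonyl chloride (Cc1ccc(cc1)S(=O)(=O)Cl, adds Ts)
Why: Sulfonylation of the primary hydroxyl makes C9 an electrophile. No bond to a stereocentre is touched.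

**Step 7**
Reactants: 8; 9 (allylmagnesium bromide)
Product: 10 ((2R,3R)-2-(but-3-en-1-yl)-3-[(3E)-4-iodo-3-methylbut-3-en-1-yl]-2-methyloxirane)
Conditions: CuI (10 mol %), THF, –40 °C → 0 °C
Reagents that add atoms: allylmagnesium bromide (C=CC[Mg]Br, adds C3H5)
Why: Cu-catalysed SN2 displacement at the primary tosylate installs C10–C11=CH2 while the epoxide survives. The epoxide carbons keep their configuration because none of their bonds are broken.

**Step 8**
Reactants: 11 (triethyl phosphonoacetate); 12 (4-bromo-2-methylbut-1-ene)
Product: 13 (ethyl 2-(diethoxyphosphoryl)-5-methylhex-5-enoate)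
Conditions: NaH, THF/DMF, 0 °C → rt
Reagents that add atoms: none (carbons come from reactant 12)
Why: Enolate alkylation of the phosphonoacetate. It installs the C14–C13–C12(Me)=CH2 side chain on the carbon that becomes C1.

**Step 9**
Reactants: 13; 14 (2,2-dimethyl-1,3-dioxan-5-one)
Product: 15 (ethyl 2-(2,2-dimethyl-1,3-dioxan-5-ylidene)-5-methylhex-5-enoate)
Conditions: NaH, THF, 0 → 65 °C
Reagents that add atoms: none
Why: HWE olefination of the symmetric ketone builds the C1=C15 tetrasubstituted alkene. Because the two ring CH2O groups are equivalent, there is no E/Z issue.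

**Step 10**
Reactants: 15
Product: 16 (4-(hydroxymethyl)-3-(3-methylbut-3-en-1-yl)furan-2(5H)-one)
Conditions: p-TsOH·H2O (cat.), MeOH, 50 °C
Reagents that add atoms: none
Why: Acetonide methanolysis frees both CH2OH groups. The one cis to the ester lactonizes, giving the butenolide (C17 in the ring, C16 as free CH2OH). This fixes the Z relationship between C2 and C17 through the ring.

**Step 11**
Reactants: 10; 16
Product: 17 (butenolide carrying the epoxy vinyl-iodide chain, C11=C12 E)
Conditions: Hoveyda–Grubbs II (10 mol %), CH2Cl2, 40 °C; 10 used in excess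
Reagents that add atoms: none (ethylene is lost)
Why: Cross-metathesis of the monosubstituted alkene of 10 with the 1,1-disubstituted alkene of 16 forms the trisubstituted, mainly E C11=C12. The tetrasubstituted butenolide alkene, vinyl iodide and epoxide are inert.

**Step 12**
Reactants: 17
Product: 18 (lactol of 17, mixture of anomers)
Conditions: DIBAL-H (2.5 equiv), toluene, –78 °C; Rochelle salt work-up
Reagents that add atoms: none (hydride only)
Why: Partial reduction of the lactone to the lactol; one equivalent is consumed by the free CH2OH. The lactol is the ring-closed form of the Z-γ-hydroxy-enal, and the anomeric centre is irrelevant because it is destroyed in the next step.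

**Step 13**
Reactants: 18
Product: 19 (macrocyclic triol: C2-OH, C16-OH and C17-OH, with E C3=C4)
Conditions: CrCl2 (8 equiv), NiCl2 (0.1 equiv), DMSO, rt, 2 mM with slow addition
Reagents that add atoms: none
Why: Intramolecular Nozaki–Hiyama–Kishi coupling. The vinyl-chromium species adds to the aldehyde released from the lactol, closing the 14-membered ring at C2–C3 with retention of the E-alkene. The C2 carbinol is set by the ring-conformational bias, which I assume favours (2R); the C1=C15 alkene stays Z (C2 cis to C17).

**Step 14**
Reactants: 19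
Product: 20 (alcohol precursor, desacetyl lobophynin B)
Conditions: PPh3, DIAD, THF, 0 °C
Reagents that add atoms: none
Why: Mitsunobu cyclodehydration. The cis primary C17 hydroxyl is activated and C2-OH closes the 2,5-dihydrofuran by 5-exo SN2 at C17. C2 itself is not inverted. The trans C16-OH cannot cyclize and is not consumed, because phosphonium formation at it is reversible.

**Step 15**
Reactants: 20
Product: 21 (lobophynin B)
Conditions: Ac2O, Et3N, DMAP (cat.), CH2Cl2, 0 °C
Reagents that add atoms: acetic anhydride (CC(=O)OC(C)=O, adds acetyl)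
Why: Chemoselective acetylation of the only free hydroxyl, C16-OH; the epoxide and dihydrofuran are unaffected.

## Compound list
1 | 4-pentyn-1-ol | OCCCC#C | starting material
2 | (E)-5-iodo-4-methylpent-4-en-1-ol | OCCC/C(C)=C/I | intermediate
3 | (E)-5-iodo-4-methylpent-4-enal | O=CCC/C(C)=C/I | intermediate
4 | triethyl 2-phosphonopropionate | CCOC(=O)C(C)P(=O)(OCC)OCC | starting material
5 | ethyl (2E,6E)-7-iodo-2,6-dimethylhepta-2,6-dienoate | CCOC(=O)/C(C)=C/CC/C(C)=C/I | intermediate
6 | (2E,6E)-7-iodo-2,6-dimethylhepta-2,6-dien-1-ol | OC/C(C)=C/CC/C(C)=C/I | intermediate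
7 | [(2R,3R)-3-[(3E)-4-iodo-3-methylbut-3-en-1-yl]-2-methyloxiran-2-yl]methanol | OC[C@@]1(C)O[C@@H]1CC/C(C)=C/I | intermediate
8 | (2R,3R)-epoxy tosylate of 7 | Cc1ccc(cc1)S(=O)(=O)OC[C@@]1(C)O[C@@H]1CC/C(C)=C/I | intermediate
9 | allylmagnesium bromide | C=CC[Mg]Br | starting material
10 | (2R,3R)-2-(but-3-en-1-yl)-3-[(3E)-4-iodo-3-methylbut-3-en-1-yl]-2-methyloxirane | C=CCC[C@@]1(C)O[C@@H]1CC/C(C)=C/I | intermediate
11 | triethyl phosphonoacetate | CCOC(=O)CP(=O)(OCC)OCC | starting material
12 | 4-bromo-2-methylbut-1-ene | C=C(C)CCBr | starting material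
13 | ethyl 2-(diethoxyphosphoryl)-5-methylhex-5-enoate | CCOC(=O)C(CCC(C)=C)P(=O)(OCC)OCC | intermediate
14 | 2,2-dimethyl-1,3-dioxan-5-one | CC1(C)OCC(=O)CO1 | starting material
15 | ethyl 2-(2,2-dimethyl-1,3-dioxan-5-ylidene)-5-methylhex-5-enoate | CCOC(=O)C(CCC(C)=C)=C1COC(C)(C)OC1 | intermediate
16 | 4-(hydroxymethyl)-3-(3-methylbut-3-en-1-yl)furan-2(5H)-one | OCC1=C(CCC(C)=C)C(=O)OC1 | intermediate
17 | cross-metathesis product (butenolide with epoxy vinyl-iodide chain) | OCC1=C(CC/C(C)=C/CC[C@@]2(C)O[C@@H]2CC/C(C)=C/I)C(=O)OC1 | intermediate
18 | lactol of 17 (anomers) | OCC1=C(CC/C(C)=C/CC[C@@]2(C)O[C@@H]2CC/C(C)=C/I)C(O)OC1 | intermediate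
19 | macrocyclic Z-ene-1,4-diol with free C16-OH (triol) | OC/C(=C1/CC/C(C)=C/CC[C@@]2(C)O[C@@H]2CC/C(C)=C/[C@H]1O)CO | intermediate
20 | desacetyl lobophynin B | OCC1=C2CC/C(C)=C/CC[C@@]3(C)O[C@@H]3CC/C(C)=C/[C@H]2OC1 | intermediate
21 | lobophynin B | CC(=O)OCC1=C2CC/C(C)=C/CC[C@@]3(C)O[C@@H]3CC/C(C)=C/[C@H]2OC1 | target

## Totals
- Total steps: 15.
- Longest linear sequence: 12 (1 → 2 → 3 → 5 → 6 → 7 → 8 → 10 → 17 → 18 → 19 → 20 → 21, counting each arrow, i.e. steps 1–7 and 11–15).

## Three steps most likely to fail
1. **Step 13, NHK macrocyclization.** The lactol may open poorly, and the diastereoselectivity at C2 is only ring-controlled.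
   - Fallback (different approach): set C2 before ring closure by Ru-catalysed asymmetric transfer hydrogenation of an alkynyl ketone, then Lindlar reduction. Close C3=C4 instead by macro-RCM of a 2-vinyl-2,5-dihydrofuran with a methallyl-terminated chain.
2. **Step 11, cross-metathesis of a monosubstituted with a 1,1-disubstituted alkene.** Yield and E/Z ratio may be poor.
   - Fallback (different approach): make C11=C12 by carboalumination of a terminal alkyne to an E-vinyl iodide, then couple it to the C10 alkylborane by B-alkyl Suzuki–Miyaura coupling, so the alkene is built from an alkyne rather than by metathesis.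
3. **Step 7, allyl-cuprate displacement on a neopentyl-type epoxy tosylate with a vinyl iodide present.** Iodine–magnesium exchange or epoxide opening could compete.
   - Fallback (different approach): convert allylic alcohol 6 to its allylic bromide and allylate it, then install the epoxide enantioselectively at the end of the fragment by Shi epoxidation. The C7=C8 alkene should react selectively because the vinyl iodide is deactivated and the terminal alkene is monosubstituted.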